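**Plan**

- The retrosynthesis first cuts the depside ester bond between the ring A carbonyl and the C4 oxygen of ring B, then the C3–C4 and C5–C6 bonds of ring B.
- Ring B is a 2,4-dioxygenated 6-propylbenzoate. Its C1 (carboxyl), C2 (oxygen), C3 and C6 (propyl) correspond to C5, C4, C3 and C6 of a 2-pyrone-5-carboxylate, and its C4 (oxygen) and C5 to a ketene acetal; this pattern is what allows a pyrone cycloaddition with loss of carbon dioxide.
- Forward, dibenzyl 3-oxopentanedioate is C-butanoylated, lactonised to the 4-hydroxy-2-pyrone and O-benzylated; the pyrone and 1,1-bis(trimethylsilyloxy)ethene then give ring B with only the C4 hydroxyl free.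
- The ring A acid comes from 5-propylresorcinol by methylation, Vilsmeier formylation and Pinnick oxidation, and is joined to the C4 hydroxyl through its acid chloride.
- Hydrogenolysis of the benzyl ester and the benzyl ether ends the route.
- The target has no stereocentre; only regiochemistry must be controlled, and it follows from the polarity of the cycloaddition and from the free/protected oxygen pattern that the cycloaddition leaves.

Key step: step 5

Assumption: dibenzyl 3-oxopentanedioate, butanoyl chloride, trimethylsilyl acetate and 5-propylresorcinol are taken as purchasable; the ketene bis(silyl) acetal is made in one step because its commercial supply is uncertain.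

**Route**

Step 1
Reactants: 1 dibenzyl 3-oxopentanedioate; 2 butanoyl chloride
Product: 3 dibenzyl 2-butanoyl-3-oxopentanedioate
Conditions: MgCl2, pyridine, CH2Cl2, 0 °C to rt; aq. HCl work-up
Reagents that add atoms: none
Why: Magnesium chelation of the β-keto ester makes the CH2 acidic enough for pyridine and directs soft C-acylation of the enolate (MgCl2/amine C-acylation of β-keto esters); one equivalent of acid chloride should keep it to mono-acylation.

Step 2
Reactants: 3 dibenzyl 2-butanoyl-3-oxopentanedioate
Product: 4 benzyl 4-hydroxy-2-oxo-6-propyl-2H-pyran-5-carboxylate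
Conditions: DBU, toluene, 80 °C; aq. HCl work-up
Reagents that add atoms: none
Why: The enolate oxygen of the butanoyl ketone attacks the distal benzyl ester in a 6-exo-trig addition–elimination (base-mediated lactonisation of a 3,5-dioxo ester to a 4-hydroxy-2-pyrone), the only ring size open to this tricarbonyl system.

Step 3
Reactants: 4 benzyl 4-hydroxy-2-oxo-6-propyl-2H-pyran-5-carboxylate
Product: 5 benzyl 4-(benzyloxy)-2-oxo-6-propyl-2H-pyran-5-carboxylate
Conditions: BnOH, PPh3, DIAD, THF, 0 °C to rt
Reagents that add atoms: benzyl alcohol, OCc1ccccc1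
Why: The vinylogous acid is an ideal Mitsunobu pronucleophile, and Mitsunobu etherification of 4-hydroxy-2-pyrones is known to alkylate the 4-oxygen and so avoids benzylation at C3 or at the lactone carbonyl oxygen.

Step 4
Reactants: 6 trimethylsilyl acetate
Product: 7 1,1-bis(trimethylsilyloxy)ethene
Conditions: LiN(iPr)2, THF, −78 °C; Me3SiCl, −78 °C to rt; filtration and distillation under argon
Reagents that add atoms: chlorotrimethylsilane, C[Si](C)(C)Cl
Why: Kinetic deprotonation of the silyl ester and O-silylation of its lithium enolate is the standard preparation of ketene bis(silyl) acetals; distillation should remove any C-silylated isomer.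

Step 5
Reactants: 5 benzyl 4-(benzyloxy)-2-oxo-6-propyl-2H-pyran-5-carboxylate; 7 1,1-bis(trimethylsilyloxy)ethene
Product: 11 benzyl 2-(benzyloxy)-4-hydroxy-6-propylbenzoate, via bicyclic lactone cycloadduct 8 (not isolated), via bis(silyloxy)cyclohexadiene 9 (not isolated), via aryl trimethylsilyl ether 10 (not isolated)
Conditions: 7 (excess), toluene, 110 °C, sealed tube; then 1 M HCl, THF, rt
Reagents that add atoms: none
Why: The electron-rich CH2 terminus of 7 adds to C6 of pyrone 5, the carbon β to the 5-ester and δ to the lactone carbonyl, while the acetal carbon bonds to C3, so that an asynchronous inverse-electron-demand Diels–Alder reaction gives bridged lactone 8; retro-(4+2) loss of CO2 then gives diene 9, 1,2-elimination of Me3SiOH aromatises it to silyl ether 10, and dilute acid frees the phenol. The closest known reaction type is the cycloaddition of 2-pyrone-5-carboxylates (coumalates) with ketene acetals, which gives 4-alkoxybenzoates after decarboxylation and loss of alcohol. Ring B is closed as a six-membered carbocycle by this intermolecular (4+2) cycloaddition, both new bonds (C3–C4 and C5–C6 of the salicylate) being made in the same operation. The two bridgehead stereocentres of 8 are transient and vanish on aromatisation, so no stereocontrol is needed. The step needs regioselectivity, which the matched polarisation of the partners (nucleophilic CH2 against electrophilic C6, cationic acetal carbon against the vinylogous-carbonate C3) should secure, and it needs a single leaving group, which the symmetric bis(silyloxy) acetal guarantees because either elimination gives the same aryl silyl ether. The 4-benzyloxy and 6-propyl groups make 5 less reactive than the parent coumalate, which is why excess 7 and 110 °C are proposed.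

Step 6
Reactants: 12 5-propylresorcinol
Product: 13 1,3-dimethoxy-5-propylbenzene
Conditions: MeI, K2CO3, acetone, reflux
Reagents that add atoms: iodomethane, CI
Why: Williamson O-methylation of both phenols under standard carbonate conditions.

Step 7
Reactants: 13 1,3-dimethoxy-5-propylbenzene
Product: 14 2,4-dimethoxy-6-propylbenzaldehyde
Conditions: POCl3, DMF, 0 °C to 70 °C; then aq. NaOAc
Reagents that add atoms: N,N-dimethylformamide, CN(C)C=O; water, O
Why: Vilsmeier–Haack formylation of 5-alkylresorcinol dimethyl ethers goes to the position ortho to one methoxy and para to the other, next to the alkyl group, which is the substitution pattern of ring A.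

Step 8
Reactants: 14 2,4-dimethoxy-6-propylbenzaldehyde
Product: 15 2,4-dimethoxy-6-propylbenzoic acid
Conditions: NaClO2, NaH2PO4, 2-methyl-2-butene, t-BuOH/H2O, rt
Reagents that add atoms: sodium chlorite, [Na+].[O-]Cl=O
Why: Pinnick oxidation converts the hindered aldehyde to the acid, and excess alkene traps hypochlorous acid before it can chlorinate the electron-rich ring.

Step 9
Reactants: 15 2,4-dimethoxy-6-propylbenzoic acid; 11 benzyl 2-(benzyloxy)-4-hydroxy-6-propylbenzoate
Product: 17 benzyl 2-(benzyloxy)-4-[(2,4-dimethoxy-6-propylbenzoyl)oxy]-6-propylbenzoate, via 2,4-dimethoxy-6-propylbenzoyl chloride 16 (not isolated)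
Conditions: (COCl)2, cat. DMF, CH2Cl2, 0 °C to rt, evaporate; then 11, Et3N, cat. DMAP, CH2Cl2, 0 °C to rt
Reagents that add atoms: none
Why: Oxalyl chloride with catalytic DMF gives the acid chloride, and DMAP-assisted acylation of the single free, unhindered C4 phenol of 11 forms the depside ester (nucleophilic acyl substitution); the two donor methoxy groups help ionisation of the hindered acyl chloride.

Step 10
Reactants: 17 benzyl 2-(benzyloxy)-4-[(2,4-dimethoxy-6-propylbenzoyl)oxy]-6-propylbenzoate
Product: 18 4-[(2,4-dimethoxy-6-propylbenzoyl)oxy]-2-hydroxy-6-propylbenzoic acid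
Conditions: H2 (1 atm), 10% Pd/C, EtOAc, rt
Reagents that add atoms: none
Why: Catalytic hydrogenolysis cleaves the benzyl ester and the benzyl aryl ether in one operation under neutral conditions that leave the depside aryl ester and the methyl ethers untouched.

**Compound list**

1 | dibenzyl 3-oxopentanedioate | O=C(CC(=O)OCc1ccccc1)CC(=O)OCc1ccccc1 | starting material
2 | butanoyl chloride | CCCC(=O)Cl | starting material
3 | dibenzyl 2-butanoyl-3-oxopentanedioate (racemic, enolisable) | CCCC(=O)C(C(=O)OCc1ccccc1)C(=O)CC(=O)OCc1ccccc1 | intermediate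
4 | benzyl 4-hydroxy-2-oxo-6-propyl-2H-pyran-5-carboxylate | CCCC1=C(C(=O)OCc2ccccc2)C(O)=CC(=O)O1 | intermediate
5 | benzyl 4-(benzyloxy)-2-oxo-6-propyl-2H-pyran-5-carboxylate | CCCC1=C(C(=O)OCc2ccccc2)C(OCc2ccccc2)=CC(=O)O1 | intermediate
6 | trimethylsilyl acetate | CC(=O)O[Si](C)(C)C | starting material
7 | 1,1-bis(trimethylsilyloxy)ethene | C=C(O[Si](C)(C)C)O[Si](C)(C)C | intermediate
8 | benzyl 5-(benzyloxy)-3-oxo-1-propyl-8,8-bis(trimethylsilyloxy)-2-oxabicyclo[2.2.2]oct-5-ene-6-carboxylate (racemic bicyclic lactone cycloadduct, formed in the flask) | CCCC12OC(=O)C(C(OCc3ccccc3)=C1C(=O)OCc1ccccc1)C(O[Si](C)(C)C)(O[Si](C)(C)C)C2 | intermediate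
9 | benzyl 6-(benzyloxy)-2-propyl-4,4-bis(trimethylsilyloxy)cyclohexa-1,5-diene-1-carboxylate (formed in the flask) | CCCC1=C(C(=O)OCc2ccccc2)C(OCc2ccccc2)=CC(O[Si](C)(C)C)(O[Si](C)(C)C)C1 | intermediate
10 | benzyl 2-(benzyloxy)-6-propyl-4-(trimethylsilyloxy)benzoate (formed in the flask) | CCCc1cc(O[Si](C)(C)C)cc(OCc2ccccc2)c1C(=O)OCc1ccccc1 | intermediate
11 | benzyl 2-(benzyloxy)-4-hydroxy-6-propylbenzoate | CCCc1cc(O)cc(OCc2ccccc2)c1C(=O)OCc1ccccc1 | intermediate
12 | 5-propylresorcinol (5-propylbenzene-1,3-diol) | CCCc1cc(O)cc(O)c1 | starting material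
13 | 1,3-dimethoxy-5-propylbenzene | CCCc1cc(OC)cc(OC)c1 | intermediate
14 | 2,4-dimethoxy-6-propylbenzaldehyde | CCCc1cc(OC)cc(OC)c1C=O | intermediate
15 | 2,4-dimethoxy-6-propylbenzoic acid | CCCc1cc(OC)cc(OC)c1C(=O)O | intermediate
16 | 2,4-dimethoxy-6-propylbenzoyl chloride (formed in the flask) | CCCc1cc(OC)cc(OC)c1C(=O)Cl | intermediate
17 | benzyl 2-(benzyloxy)-4-[(2,4-dimethoxy-6-propylbenzoyl)oxy]-6-propylbenzoate | CCCc1cc(OC(=O)c2c(CCC)cc(OC)cc2OC)cc(OCc2ccccc2)c1C(=O)OCc1ccccc1 | intermediate
18 | 4-[(2,4-dimethoxy-6-propylbenzoyl)oxy]-2-hydroxy-6-propylbenzoic acid (CNP0398006.0) | CCCc1cc(OC(=O)c2c(CCC)cc(OC)cc2OC)cc(O)c1C(=O)O | target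

**Step count and risks**

Total step count: 10. Longest linear sequence: 6 steps (steps 1, 2, 3, 5, 9, 10). The ring A arm (steps 6, 7, 8) and the ketene acetal arm (step 4) are shorter and converge at steps 9 and 5.

Steps most likely to fail:

1. Step 5. The cycloaddition may be too slow on the donor-substituted, 6-alkylated pyrone, or the first bond may form and silyl transfer may then stop the sequence before ring closure. The fallback builds ring B from 5-propylresorcinol 12 without a cycloaddition. Kolbe–Schmitt-type ortho-carboxylation with methyl magnesium carbonate (MeOMgOCO2Me, DMF, 120 °C, then aq. HCl) should give 2,4-dihydroxy-6-propylbenzoic acid F1. Carboxylate benzylation (BnBr, KHCO3, DMF) should give benzyl 2,4-dihydroxy-6-propylbenzoate F2. Acylation with acid chloride 16 (Et3N, DMAP, CH2Cl2) should go to the 4-hydroxyl, because the 2-hydroxyl is held in a hydrogen bond to the ester, and give benzyl 4-[(2,4-dimethoxy-6-propylbenzoyl)oxy]-2-hydroxy-6-propylbenzoate F3. Hydrogenolysis of F3 (H2, Pd/C, EtOAc) rejoins the route at target 18.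

2. Step 4. Silylation of the acetate enolate may go to carbon instead of oxygen, and the volatile, moisture-sensitive acetal may be lost on isolation. The fallback sets out from pyrone 5 and changes the dienophile to the bulkier silyl series, where O-silylation of acetate enolates is dependable. Purchased tert-butyldimethylsilyl acetate, LiN(iPr)2 and t-BuMe2SiCl in THF/DMPU at −78 °C should give 1,1-bis(tert-butyldimethylsilyloxy)ethene F4. Heating F4 with 5 in toluene should give, by the same cycloaddition, decarboxylation and silanol loss, the stable benzyl 2-(benzyloxy)-4-(tert-butyldimethylsilyloxy)-6-propylbenzoate F5. A separate fluoride desilylation (Bu4NF, THF, 0 °C) then rejoins the route at phenol 11.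

3. Step 2. Under base, retro-Claisen loss of the butanoyl group or attack of liberated benzyl alkoxide on the tricarbonyl system may compete with lactonisation. The fallback sets out from butanoyl chloride 2 and assembles the pyrone from a β-keto ester and a malonyl unit. Acylation of Meldrum's acid (pyridine, CH2Cl2, 0 °C) should give 5-(1-hydroxybutylidene)-2,2-dimethyl-1,3-dioxane-4,6-dione F6. Heating F6 with benzyl alcohol in toluene should give benzyl 3-oxohexanoate F7. Condensation of F7 with malonyl dichloride (C-acylation at the α-carbon, then ring closure through the ketone enol oxygen) should give 4-hydroxypyrone 4, where the route is rejoined.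

Further compounds
F1 | step 5 | 2,4-dihydroxy-6-propylbenzoic acid | CCCc1cc(O)cc(O)c1C(=O)O
F2 | step 5 | benzyl 2,4-dihydroxy-6-propylbenzoate | CCCc1cc(O)cc(O)c1C(=O)OCc1ccccc1
F3 | step 5 | benzyl 4-[(2,4-dimethoxy-6-propylbenzoyl)oxy]-2-hydroxy-6-propylbenzoate | CCCc1cc(OC(=O)c2c(CCC)cc(OC)cc2OC)cc(O)c1C(=O)OCc1ccccc1
F4 | step 4 | 1,1-bis(tert-butyldimethylsilyloxy)ethene | C=C(O[Si](C)(C)C(C)(C)C)O[Si](C)(C)C(C)(C)C
F5 | step 4 | benzyl 2-(benzyloxy)-4-(tert-butyldimethylsilyloxy)-6-propylbenzoate | CCCc1cc(O[Si](C)(C)C(C)(C)C)cc(OCc2ccccc2)c1C(=O)OCc1ccccc1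
F6 | step 2 | 5-(1-hydroxybutylidene)-2,2-dimethyl-1,3-dioxane-4,6-dione | CCCC(O)=C1C(=O)OC(C)(C)OC1=O
F7 | step 2 | benzyl 3-oxohexanoate | CCCC(=O)CC(=O)OCc1ccccc1
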